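**Retrosynthetic overview**
- Feature: the CH2 carbon (C1'') of each prenyl group sits on a ring carbon ortho to a phenolic oxygen (C8 of ring A beside C7–OH, C2' of ring B beside C3'–OH), so both aryl–CH2 bonds can be delivered from oxygen by [3,3] shifts.
- Target 10 ⇐ its 5-O-acetate 9 (ammonolysis) ⇐ 5-O-acetyl 7,3'-bis(1,1-dimethylallyl) ether 5, by a double ortho-Claisen rearrangement forming C8–C1'' and C2'–C1''.
- 5 ⇐ bis(1,1-dimethylpropargyl) ether 4 (semi-hydrogenation) ⇐ 3 (acetylation of O5) ⇐ (2S)-hesperetin 1 + 3-chloro-3-methylbut-1-yne 2 (O-alkylation at O7 and O3').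
- O5 is masked as the acetate for the key step: left free and hydrogen-bonded to the C4 carbonyl, the 5-OH would steer the ring A shift to C6, not C8.
- No ring is formed; rings A, B and C and the C2 stereocentre come unchanged from 1.

Key step: step 4

Numbering: flavanone numbering (ring C: O1, C2, C3, C4; ring A: C4a to C8a; ring B primed; prenyl carbons double-primed).
Assumption: (2S)-hesperetin is bought as the single enantiomer (it can also be released from citrus hesperidin by enzymatic deglycosylation), and its optical purity is checked before use.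
Assumption: in step 4 the ring B ether is taken to rearrange first; the order of the two shifts does not change the product.

**Step 1**
Reactants: 1 (2S)-hesperetin; 2 3-chloro-3-methylbut-1-yne (2.6 equiv)
Product: 3 (2S)-hesperetin 7,3'-bis(1,1-dimethylpropargyl) ether
Conditions: DBU (2.2 equiv), CuCl2 (1 mol%), MeCN, −5 to 0 °C
Reagents that add atoms: none
Why: Copper-catalysed propargylic O-alkylation of phenoxides takes the two free phenols O7 and O3' and leaves the chelated, least acidic 5-OH alone, while the low temperature, the phenoxide character of ring A and the 4'-methoxy group (no quinone methide path) should keep ring C from opening to the chalcone.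

**Step 2**
Reactants: 3 (2S)-hesperetin 7,3'-bis(1,1-dimethylpropargyl) ether
Product: 4 (2S)-5-O-acetylhesperetin 7,3'-bis(1,1-dimethylpropargyl) ether
Conditions: Ac2O, pyridine, DMAP (cat.), CH2Cl2, 0 °C to rt
Reagents that add atoms: acetic anhydride, CC(=O)OC(C)=O
Why: DMAP-catalysed O-acylation esterifies the only remaining phenol, which removes the 5-OH···O=C4 chelate and places a screening group beside C6 before the rearrangement.

**Step 3**
Reactants: 4 (2S)-5-O-acetylhesperetin 7,3'-bis(1,1-dimethylpropargyl) ether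
Product: 5 (2S)-5-O-acetylhesperetin 7,3'-bis(1,1-dimethylallyl) ether
Conditions: H2 (1 atm), Pd/CaCO3 poisoned with Pb(OAc)2 (Lindlar catalyst), quinoline, EtOAc, rt, stopped after 2 equiv H2
Reagents that add atoms: none
Why: Lindlar semi-hydrogenation stops the two terminal alkynes at the vinyl stage, and the aryl ketone, the aryl acetate and the tertiary aryl ethers are inert over the poisoned catalyst.

**Step 4**
Reactants: 5 (2S)-5-O-acetylhesperetin 7,3'-bis(1,1-dimethylallyl) ether
Product: 9 (2S)-5-O-acetyl-8,2'-diprenylhesperetin, via ring B ortho-dienone 6 (not isolated), via ring B rearranged mono-ether 7 (not isolated), via ring A ortho-dienone 8 (not isolated)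
Conditions: degassed o-xylene, 130 °C, Ar
Reagents that add atoms: none
Why: Each 1,1-dimethylallyl aryl ether undergoes a concerted, suprafacial [3,3] shift through a chair-like transition state (aromatic ortho-Claisen rearrangement) that joins the terminal vinyl carbon to the ortho ring carbon, and the ortho-dienone then tautomerises to the phenol, so the tertiary ether ends up as a linear 3-methylbut-2-enyl group; this is the known Claisen route from 1,1-dimethylallyl aryl ethers to ortho-prenylphenols, which has been applied to flavonoid ethers. No ring is closed and no stereocentre is made; C2 is a spectator and should hold in the neutral, aprotic medium at a temperature that the geminal methyl groups keep near 130 °C. On ring B the shift has only one possible end, C2', because the other ortho carbon C4' carries the methoxy group. On ring A the step needs C8 over C6: with a free 5-OH the hydrogen bond to the C4 carbonyl would favour the C4a=C5, C6=C7 bond pattern and send the allyl group to C6, as in 2-hydroxy-4-allyloxyacetophenones, so O5 is acetylated. In the acetate the strongest donor–acceptor path is O1–C8a=C4a–C4=O, which gives C7–C8 the greater double-bond character, and the acetoxy group, which turns away from the peri carbonyl toward C6, screens that carbon.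

**Step 5**
Reactants: 9 (2S)-5-O-acetyl-8,2'-diprenylhesperetin
Product: 10 (2S)-5,7,3'-trihydroxy-4'-methoxy-8,2'-diprenylflavanone (target)
Conditions: NH3 (7 N in MeOH), 0 °C; then aqueous work-up at pH 5
Reagents that add atoms: none
Why: Ammonolysis of the activated aryl acetate (acyl transfer to NH3) is fast at 0 °C, and ammonia is too weak a base to deprotonate C3, so the 5-OH should be freed without opening ring C or touching the prenyl groups.

**Compound list**
1 | (2S)-hesperetin, (2S)-5,7-dihydroxy-2-(3-hydroxy-4-methoxyphenyl)chroman-4-one | COc1ccc([C@@H]2CC(=O)c3c(O)cc(O)cc3O2)cc1O | starting material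
2 | 3-chloro-3-methylbut-1-yne (2-chloro-2-methylbut-3-yne) | CC(C)(Cl)C#C | starting material
3 | (2S)-5-hydroxy-2-[4-methoxy-3-(2-methylbut-3-yn-2-yloxy)phenyl]-7-(2-methylbut-3-yn-2-yloxy)chroman-4-one | COc1ccc([C@@H]2CC(=O)c3c(O)cc(OC(C)(C)C#C)cc3O2)cc1OC(C)(C)C#C | intermediate
4 | (2S)-5-acetoxy-2-[4-methoxy-3-(2-methylbut-3-yn-2-yloxy)phenyl]-7-(2-methylbut-3-yn-2-yloxy)chroman-4-one | COc1ccc([C@@H]2CC(=O)c3c(OC(C)=O)cc(OC(C)(C)C#C)cc3O2)cc1OC(C)(C)C#C | intermediate
5 | (2S)-5-acetoxy-2-[4-methoxy-3-(2-methylbut-3-en-2-yloxy)phenyl]-7-(2-methylbut-3-en-2-yloxy)chroman-4-one | COc1ccc([C@@H]2CC(=O)c3c(OC(C)=O)cc(OC(C)(C)C=C)cc3O2)cc1OC(C)(C)C=C | intermediate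
6 | ring B ortho-dienone: (2S)-5-acetoxy-2-[4-methoxy-6-(3-methylbut-2-enyl)-5-oxocyclohexa-1,3-dien-1-yl]-7-(2-methylbut-3-en-2-yloxy)chroman-4-one, both epimers at the transient sp3 carbon C2' | COC1=CC=C([C@@H]2CC(=O)c3c(OC(C)=O)cc(OC(C)(C)C=C)cc3O2)C(CC=C(C)C)C1=O | intermediate (not isolated)
7 | ring B rearranged mono-ether: (2S)-5-acetoxy-2-[3-hydroxy-4-methoxy-2-(3-methylbut-2-enyl)phenyl]-7-(2-methylbut-3-en-2-yloxy)chroman-4-one | COc1ccc([C@@H]2CC(=O)c3c(OC(C)=O)cc(OC(C)(C)C=C)cc3O2)c(CC=C(C)C)c1O | intermediate (not isolated)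
8 | ring A ortho-dienone: (2S)-5-acetoxy-2-[3-hydroxy-4-methoxy-2-(3-methylbut-2-enyl)phenyl]-8-(3-methylbut-2-enyl)-2,3-dihydrochromene-4,7(8H)-dione, both epimers at the transient sp3 carbon C8 | COc1ccc([C@@H]2CC(=O)C3=C(O2)C(CC=C(C)C)C(=O)C=C3OC(C)=O)c(CC=C(C)C)c1O | intermediate (not isolated)
9 | (2S)-5-acetoxy-7-hydroxy-2-[3-hydroxy-4-methoxy-2-(3-methylbut-2-enyl)phenyl]-8-(3-methylbut-2-enyl)chroman-4-one | COc1ccc([C@@H]2CC(=O)c3c(OC(C)=O)cc(O)c(CC=C(C)C)c3O2)c(CC=C(C)C)c1O | intermediate
10 | (2S)-5,7-dihydroxy-2-[3-hydroxy-4-methoxy-2-(3-methylbut-2-enyl)phenyl]-8-(3-methylbut-2-enyl)chroman-4-one | COc1ccc([C@@H]2CC(=O)c3c(O)cc(O)c(CC=C(C)C)c3O2)c(CC=C(C)C)c1O | target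

**Step count**
Total steps: 5. Longest linear sequence: 5 steps (1 → 3 → 4 → 5 → 9 → 10).

**Steps most likely to fail**

1. Step 4. The ring A shift may go to C6 in competition with C8, the tertiary ethers may lose isoprene by elimination before they rearrange, and prolonged heating may erode C2. Fallback: the C8 prenyl group is delivered from O5 by a Claisen–Cope sequence instead of from O7. Setting out from 1, acylation of the most acidic 7-OH (pivaloyl chloride, Et3N, CH2Cl2, −20 °C) should give (2S)-7-O-pivaloylhesperetin F1. Neutral O-allylation of the 3'-OH with tert-butyl 2-methylbut-3-en-2-yl carbonate and zerovalent palladium (Pd(PPh3)4, THF, 0 °C) should give the 3'-(1,1-dimethylallyl) ether F2. Mitsunobu etherification of the chelated 5-OH with 3-methylbut-2-en-1-ol (PPh3, DIAD, THF) should give the 5-O-prenyl ether F3. Heating with Eu(fod)3 (the europium tris-chelate of 6,6,7,7,8,8,8-heptafluoro-2,2-dimethyloctane-3,5-dione) in chlorobenzene at 60 and then 120 °C should move the 5-O-prenyl group to C6, its only free ortho carbon, and on by a Cope shift to C8, while the ring B ether shifts to C2', to give (2S)-7-O-pivaloyl-8,2'-diprenylhesperetin F4. K2CO3 in MeOH at 0 °C then removes the pivalate and the route is rejoined at 10.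

2. Step 1. The amidine base may open ring C to the chalcone and so erode C2, and alkylation may be incomplete at the hindered O3' or spill over to O5. Fallback: the allyl ethers are installed directly under neutral conditions. Setting out from 1, decarboxylative O-allylation with tert-butyl 2-methylbut-3-en-2-yl carbonate and zerovalent palladium (Pd(PPh3)4, THF, 0 °C, branched ether under kinetic control) should give (2S)-hesperetin 7,3'-bis(1,1-dimethylallyl) ether F5. Acetylation at O5 (Ac2O, pyridine, DMAP) rejoins the route at 5, so that no alkyne and no semi-hydrogenation are needed.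

3. Step 2. Acylation of the hydrogen-bonded 5-OH may be sluggish, and forcing it with base may open ring C. Fallback: O5 is capped as a silyl ether. Setting out from 3, TBSCl and imidazole in DMF should give the 5-O-tert-butyldimethylsilyl bis(1,1-dimethylpropargyl) ether F6. Lindlar semi-hydrogenation as in step 3 should give the 5-O-silyl bis(1,1-dimethylallyl) ether F7. The double Claisen shift in o-xylene at 130 °C, with C6 screened by the silyl group, should give the 5-O-silyl-8,2'-diprenyl compound F8. Buffered fluoride (TBAF, AcOH, THF, 0 °C) then frees O5 and the route is rejoined at 10.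

**Further compounds**
F1 | step 4 | (2S)-7-O-pivaloylhesperetin | COc1ccc([C@@H]2CC(=O)c3c(O)cc(OC(=O)C(C)(C)C)cc3O2)cc1O
F2 | step 4 | (2S)-7-O-pivaloylhesperetin 3'-(1,1-dimethylallyl) ether | COc1ccc([C@@H]2CC(=O)c3c(O)cc(OC(=O)C(C)(C)C)cc3O2)cc1OC(C)(C)C=C
F3 | step 4 | (2S)-5-O-prenyl-7-O-pivaloylhesperetin 3'-(1,1-dimethylallyl) ether | COc1ccc([C@@H]2CC(=O)c3c(OCC=C(C)C)cc(OC(=O)C(C)(C)C)cc3O2)cc1OC(C)(C)C=C
F4 | step 4 | (2S)-7-O-pivaloyl-8,2'-diprenylhesperetin | COc1ccc([C@@H]2CC(=O)c3c(O)cc(OC(=O)C(C)(C)C)c(CC=C(C)C)c3O2)c(CC=C(C)C)c1O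
F5 | step 1 | (2S)-hesperetin 7,3'-bis(1,1-dimethylallyl) ether | COc1ccc([C@@H]2CC(=O)c3c(O)cc(OC(C)(C)C=C)cc3O2)cc1OC(C)(C)C=C
F6 | step 2 | (2S)-5-O-tert-butyldimethylsilylhesperetin 7,3'-bis(1,1-dimethylpropargyl) ether | COc1ccc([C@@H]2CC(=O)c3c(O[Si](C)(C)C(C)(C)C)cc(OC(C)(C)C#C)cc3O2)cc1OC(C)(C)C#C
F7 | step 2 | (2S)-5-O-tert-butyldimethylsilylhesperetin 7,3'-bis(1,1-dimethylallyl) ether | COc1ccc([C@@H]2CC(=O)c3c(O[Si](C)(C)C(C)(C)C)cc(OC(C)(C)C=C)cc3O2)cc1OC(C)(C)C=C
F8 | step 2 | (2S)-5-O-tert-butyldimethylsilyl-8,2'-diprenylhesperetin | COc1ccc([C@@H]2CC(=O)c3c(O[Si](C)(C)C(C)(C)C)cc(O)c(CC=C(C)C)c3O2)c(CC=C(C)C)c1O
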